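**Plan**

- Target: the achiral meso trans,trans 3,3''-biflavanone (2S,3R,2''R,3''S), two mirror-image liquiritigenin halves joined C3–C3''. Only relative configuration has to be controlled.
- Cuts: the four O-benzyl groups; then in each pyranone ring (ring C) the O1–C2 bond and the C2–C3 bond, which leaves a 1,4-bis(2-hydroxyaryl)butane-1,4-dione and two aryl aldehydes; last the central C3–C3'' bond, as the union of a resacetophenone ether with the α-bromo ketone made from the same ether.
- Enabling feature: C2 carries O1 (the ring A phenol oxygen ortho to the C4 acyl group) and is β to the C4 ketone. This β-aryloxy ketone forms by 6-endo oxa-Michael addition and reopens by E1cB, and C3–H is α to C4=O, so all four stereocenters are labile under the ring-forming conditions.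
- Forward: C3–C3'' first (α-bromination, then zinc-mediated ketone/bromo ketone coupling), the ortho phenols are unmasked, then one flask runs aldol condensation/oxa-Michael twice, closing ring C of one half and then of the other.
- Stereochemistry: thermodynamic and crystallization-driven funnelling during the annulation to diequatorial trans,trans rings in the centrosymmetric meso pairing; neutral hydrogenolysis keeps it.

Key step: step 5

Assumption: the target is the meso isomer, so chiral intermediates are racemic and their SMILES show one enantiomer with the correct relative configuration.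

**Step 1**
Reactants: 1 2',4'-dihydroxyacetophenone
Product: 2 2',4'-bis(benzyloxy)acetophenone
Conditions: BnBr (2.5 equiv), K2CO3 (3 equiv), DMF, 80 °C
Reagents that add atoms: benzyl bromide, BrCc1ccccc1
Why: Williamson ether synthesis; in hot DMF the hydrogen-bonded ortho phenol should alkylate as well as the para phenol.

**Step 2**
Reactants: 2 2',4'-bis(benzyloxy)acetophenone
Product: 3 2-bromo-1-[2,4-bis(benzyloxy)phenyl]ethan-1-one
Conditions: CuBr2 (2 equiv), EtOAc–CHCl3 (1:1), reflux
Reagents that add atoms: CuBr2 (dibromide of divalent copper), [Cu+2].[Br-].[Br-]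
Why: selective α-bromination of an aryl methyl ketone with CuBr2 through its copper-bound enol; the heterogeneous reagent keeps free bromine low, so the electron-rich ring and the benzyl ethers should be left alone.

**Step 3**
Reactants: 2 2',4'-bis(benzyloxy)acetophenone, 3 2-bromo-1-[2,4-bis(benzyloxy)phenyl]ethan-1-one
Product: 4 1,4-bis[2,4-bis(benzyloxy)phenyl]butane-1,4-dione
Conditions: ZnCl2 (2 equiv), Et2NH (1.5 equiv), t-BuOH (1.5 equiv), toluene, 20 °C, 48 h
Reagents that add atoms: none
Why: zinc-mediated coupling of a methyl ketone with an α-bromo ketone to a 1,4-diketone (soft enolization with ZnCl2 and an amine): the zinc enolate of 2 should be alkylated at carbon by 3 to form the CH2–CH2 bond that becomes C3–C3''; because both partners carry the same aryl group, direct displacement and the aldol/rearrangement pathway give the same symmetric diketone, and no stereocenter is formed.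

**Step 4**
Reactants: 4 1,4-bis[2,4-bis(benzyloxy)phenyl]butane-1,4-dione
Product: 5 1,4-bis[4-(benzyloxy)-2-hydroxyphenyl]butane-1,4-dione
Conditions: MgBr2·OEt2 (4 equiv), toluene–Et2O (10:1), 80 °C; then 1 M HCl
Reagents that add atoms: none
Why: chelation-controlled debenzylation: magnesium held between the ketone oxygen and the ortho ether oxygen should activate only that O–CH2Ph bond toward bromide, while the para benzyl ethers cannot form the chelate and should stay.

**Step 5**
Reactants: 5 1,4-bis[4-(benzyloxy)-2-hydroxyphenyl]butane-1,4-dione, 6 4-(benzyloxy)benzaldehyde (2.4 equiv)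
Product: 10 meso tetra-O-benzyl biflavanone (2S,3R,2''R,3''S)-7,7''-bis(benzyloxy)-2,2''-bis[4-(benzyloxy)phenyl]-3,3''-bichroman-4,4''-dione, via mono-arylidene diketone 7 (not isolated), via trans-3-phenacylflavanone 8 (not isolated), via flavanonyl chalcone 9 (not isolated)
Conditions: pyrrolidine (2 equiv), EtOH–toluene (4:1), 80 °C, 48 h; slow cooling to 20 °C, slurry aged 24 h, filtration
Reagents that add atoms: none
Why: Pyrrolidine should condense the α-carbon of each aryl ketone with the aldehyde (Mannich-type addition to the aldehyde-derived iminium ion, then loss of the amine) to an α-substituted 2'-hydroxychalcone (7, and 9 once the first ring has closed to 8), and the ortho phenol of ring A then adds to the β-carbon of the enone to form the O1–C2 bond, the last such addition (9 to 10) closing the second pyranone ring. The closest known reaction type is the amine-mediated aldol condensation/oxa-Michael annulation of 2'-hydroxyaryl alkyl ketones with aryl aldehydes (Kabbe-type condensation), which is known to deliver trans-3-substituted flavanones. Both rings close in the 6-endo-trig mode. C2 and C2'' are set in the oxa-Michael additions and C3 and C3'' by protonation of the resulting enolate; since the addition reverses by E1cB and C3 epimerizes through the enol, these centers are under thermodynamic control and each ring should settle with the aryl group and the C3 substituent trans-diequatorial. The step needs the unlike (meso) pairing of the two trans rings; it should be favored because only this isomer has a staggered conformer about C3–C3'' with C2/C2'' anti and the C4/C4'' carbonyls anti (centrosymmetric, opposed dipoles), and its crystallization from the equilibrating mixture should drain the C2-symmetric isomer into it. Chemoselectivity rests on the ortho relation of each phenol to its own acyl group (six-membered instead of seven-membered closure) and on the secondary amine, which cannot form a pyrrole with the 1,4-diketone.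

**Step 6**
Reactants: 10 meso tetra-O-benzyl biflavanone
Product: 11 (2S,3R,2''R,3''S)-7,7''-dihydroxy-2,2''-bis(4-hydroxyphenyl)-3,3''-bichroman-4,4''-dione (target)
Conditions: H2 (1 atm), 10% Pd/C, THF–MeOH (1:1), 20 °C, stopped after uptake of 4 equiv H2; crystallization from aqueous MeOH
Reagents that add atoms: none
Why: catalytic hydrogenolysis of the four aryl benzyl ethers; the neutral medium should allow neither retro-oxa-Michael opening nor enolization, so the four stereocenters are kept.

**Compound list**

1 | 2',4'-dihydroxyacetophenone | CC(=O)c1ccc(O)cc1O | starting material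
2 | 2',4'-bis(benzyloxy)acetophenone | CC(=O)c1ccc(OCc2ccccc2)cc1OCc1ccccc1 | intermediate
3 | 2-bromo-1-[2,4-bis(benzyloxy)phenyl]ethan-1-one | O=C(CBr)c1ccc(OCc2ccccc2)cc1OCc1ccccc1 | intermediate
4 | 1,4-bis[2,4-bis(benzyloxy)phenyl]butane-1,4-dione | O=C(CCC(=O)c1ccc(OCc2ccccc2)cc1OCc1ccccc1)c1ccc(OCc2ccccc2)cc1OCc1ccccc1 | intermediate
5 | 1,4-bis[4-(benzyloxy)-2-hydroxyphenyl]butane-1,4-dione | O=C(CCC(=O)c1ccc(OCc2ccccc2)cc1O)c1ccc(OCc2ccccc2)cc1O | intermediate
6 | 4-(benzyloxy)benzaldehyde | O=Cc1ccc(OCc2ccccc2)cc1 | starting material
7 | (E)-2-[4-(benzyloxy)benzylidene]-1,4-bis[4-(benzyloxy)-2-hydroxyphenyl]butane-1,4-dione | O=C(C/C(=C\c1ccc(OCc2ccccc2)cc1)C(=O)c1ccc(OCc2ccccc2)cc1O)c1ccc(OCc2ccccc2)cc1O | intermediate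
8 | rac-(2S,3R)-7-(benzyloxy)-2-[4-(benzyloxy)phenyl]-3-{2-[4-(benzyloxy)-2-hydroxyphenyl]-2-oxoethyl}chroman-4-one (trans) | O=C1c2ccc(OCc3ccccc3)cc2O[C@H](c2ccc(OCc3ccccc3)cc2)[C@H]1CC(=O)c1ccc(OCc2ccccc2)cc1O | intermediate
9 | rac-(2S,3R)-7-(benzyloxy)-2-[4-(benzyloxy)phenyl]-3-{(1E)-3-[4-(benzyloxy)-2-hydroxyphenyl]-1-[4-(benzyloxy)phenyl]-3-oxoprop-1-en-2-yl}chroman-4-one (trans) | O=C1c2ccc(OCc3ccccc3)cc2O[C@H](c2ccc(OCc3ccccc3)cc2)[C@H]1/C(=C\c1ccc(OCc2ccccc2)cc1)C(=O)c1ccc(OCc2ccccc2)cc1O | intermediate
10 | meso-(2S,3R,2''R,3''S)-7,7''-bis(benzyloxy)-2,2''-bis[4-(benzyloxy)phenyl]-3,3''-bichroman-4,4''-dione | O=C1c2ccc(OCc3ccccc3)cc2O[C@H](c2ccc(OCc3ccccc3)cc2)[C@H]1[C@@H]1C(=O)c2ccc(OCc3ccccc3)cc2O[C@H]1c1ccc(OCc2ccccc2)cc1 | intermediate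
11 | meso-(2S,3R,2''R,3''S)-7,7''-dihydroxy-2,2''-bis(4-hydroxyphenyl)-3,3''-bichroman-4,4''-dione | O=C1c2ccc(O)cc2O[C@H](c2ccc(O)cc2)[C@H]1[C@@H]1C(=O)c2ccc(O)cc2O[C@H]1c1ccc(O)cc1 | target

**Totals**

Total step count: 6. Longest linear sequence: 6 steps (1 → 2 → 3 → 4 → 5 → 10 → 11); ketone 2 also enters step 3 as the second partner, and aldehyde 6 is bought.

**Steps most likely to fail**

Step 5. The stereochemical funnelling may stay incomplete: the benzyl-protected rings may reopen too slowly for the C2-symmetric trans,trans diastereomer to drain into the meso form, or the two forms may crystallize together. The fallback moves stereocontrol from the protected annulation product to the free target. It sets out from 10 as obtained in admixture with rac-(2S,3R,2''S,3''R)-7,7''-bis(benzyloxy)-2,2''-bis[4-(benzyloxy)phenyl]-3,3''-bichroman-4,4''-dione F1. The mixture is hydrogenolysed under the conditions of step 6 to 11 and rac-(2S,3R,2''S,3''R)-7,7''-dihydroxy-2,2''-bis(4-hydroxyphenyl)-3,3''-bichroman-4,4''-dione F2. This mixture is then equilibrated with NaOAc in aqueous EtOH at 60 °C, where the free 4'-hydroxyl should open each pyranone ring through a p-quinone methide/chalcone phenolate much faster than the benzyl ethers can. Compound 11 is withdrawn by seeded crystallization or by preparative HPLC with return of F2 to the equilibration; the route is rejoined at 11.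

Step 3. The zinc enolate may add to the carbonyl group of 3 and stall at the aldol or epoxide stage, or 3 may be consumed by the amine, so that little diketone forms. The fallback replaces the direct coupling by alkylation of a stabilized β-keto ester enolate followed by loss of the ester. It sets out from 2, which is C-acylated with dimethyl carbonate (NaH, THF, reflux) to methyl 3-[2,4-bis(benzyloxy)phenyl]-3-oxopropanoate F3. Alkylation of F3 with bromo ketone 3 (K2CO3, acetone, 20 °C) should give rac-methyl (2R)-2-[2,4-bis(benzyloxy)benzoyl]-4-[2,4-bis(benzyloxy)phenyl]-4-oxobutanoate F4. Krapcho demethoxycarbonylation (LiCl, wet DMSO, 130 °C) then removes the ester, and the route is rejoined at 4.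

Step 4. Chelation control may be lost, with cleavage of the para benzyl ethers alongside the ortho ones or incomplete removal of the ortho ones. The fallback gives up selective cleavage in favor of selective re-protection. It sets out from 4, which is fully debenzylated with H2 and 10% Pd/C in THF–MeOH to 1,4-bis(2,4-dihydroxyphenyl)butane-1,4-dione F5. Treatment with BnBr (2.1 equiv) and K2CO3 in acetone at reflux should then benzylate only the two para hydroxyls, because the ortho hydroxyls are hydrogen-bonded to the ketones and are much less nucleophilic. The route is rejoined at 5.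

**Further compounds**

F1 | step 5 | rac-(2S,3R,2''S,3''R)-7,7''-bis(benzyloxy)-2,2''-bis[4-(benzyloxy)phenyl]-3,3''-bichroman-4,4''-dione | O=C1c2ccc(OCc3ccccc3)cc2O[C@H](c2ccc(OCc3ccccc3)cc2)[C@H]1[C@H]1C(=O)c2ccc(OCc3ccccc3)cc2O[C@@H]1c1ccc(OCc2ccccc2)cc1
F2 | step 5 | rac-(2S,3R,2''S,3''R)-7,7''-dihydroxy-2,2''-bis(4-hydroxyphenyl)-3,3''-bichroman-4,4''-dione | O=C1c2ccc(O)cc2O[C@H](c2ccc(O)cc2)[C@H]1[C@H]1C(=O)c2ccc(O)cc2O[C@@H]1c1ccc(O)cc1
F3 | step 3 | methyl 3-[2,4-bis(benzyloxy)phenyl]-3-oxopropanoate | COC(=O)CC(=O)c1ccc(OCc2ccccc2)cc1OCc1ccccc1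
F4 | step 3 | rac-methyl (2R)-2-[2,4-bis(benzyloxy)benzoyl]-4-[2,4-bis(benzyloxy)phenyl]-4-oxobutanoate | COC(=O)[C@H](CC(=O)c1ccc(OCc2ccccc2)cc1OCc1ccccc1)C(=O)c1ccc(OCc2ccccc2)cc1OCc1ccccc1
F5 | step 4 | 1,4-bis(2,4-dihydroxyphenyl)butane-1,4-dione | O=C(CCC(=O)c1ccc(O)cc1O)c1ccc(O)cc1O
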